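## Analysis of the target

Target 23 is an ether-linked dimer of two 2-(2-phenylethyl)chromone units: unit A is an aromatic 7'-methoxychromone whose C6' oxygen is bonded to C8 of unit B, a 5,6,7,8-tetrahydrochromone. Ring B (C4a–C5–C6–C7–C8–C8a) carries hydroxyls at C5, C6 and C7 and four contiguous stereocentres, (5S,6R,7S,8S), with O5/O6 trans, O6/O7 trans and O7/O8 cis. The C5 and C8 oxygens are both allylic to the C4a=C8a bond, and C5–O is in addition vinylogously β to the C4 carbonyl, so loss of water or of the phenol from ring B towards an aromatic chromone threatens under strong acid or base. The hard points are the secondary alkyl aryl ether at C8, which is cis to O7 and therefore cannot come from an epoxide opening or a single SN2 step on a cis-diol, and the annulation of pyranone B onto a cyclohexane with four oxygen substituents. The strategy rests on a repeat: in both pyranones C2 carries the same 2-phenylethyl chain and is bonded to C3. Cutting O1–C2 and C2–C3 in unit B, and O1'–C2' and C2'–C3' in unit A, leaves two methyl ketones and two identical 3-phenylpropanoyl units. The methyl ketones are the acetyl group on C4a' of a 2-hydroxyacetophenone (ring A) and the acetyl group on C4a of a 2-acetylcyclohexanone enol (ring B, enol oxygen on C8a), so both heterocycles can be finished from one bis-methyl ketone, 18, in which all four stereocentres are already in place.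

## Retrosynthetic reasoning

Ring B atoms carry the locants of 23 (C4a, C5–C8, C8a; primed locants for unit A) in every intermediate.

23 to 22. Only the three O–Si bonds are cut. The triol is kept masked until the last step because it is the part most prone to elimination next to the pyranone. The forward step must remove three secondary silyl ethers without ionising C5–O or C8–O.

22 to 21. Both pyranones are opened at O1–C2 and O1'–C2'. These C–O bonds form readily from an open 1,3-dicarbonyl array (phenol or enol oxygen onto a ketone, then loss of water), so cutting them exposes the bis-1,3-diketone 21 at no cost in control. The forward step is a double cyclodehydration.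

21 to 18 and two molecules of 20. C2–C3 and C2'–C3' are cut. Each joins a ketone α-carbon to an acyl carbon, and the same acyl unit occurs twice; a cut at C3–C4 instead would need two different nucleophile/electrophile pairs. What is gained is that one reagent, 20, supplies C2 and the side chain of both heterocycles, and that 18 already holds every stereocentre. The forward step must acylate the polyanion of 18 at the two methyl carbons only.

18 to 17 to 15. The phenol is traced to its benzyl ether, the C4a acetyl group to a 1-ethoxyvinyl group, and the C5 silyl ether to the C5 alcohol. The acetyl group is kept masked until O5 is silylated, so that neither a free β-hydroxy diketone nor a 2-acyl enone has to be handled.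

15 to 13. The C5–O bond is cut. C5 is the β-carbon of the C8a enone, so the oxygen can enter by conjugate borylation and C–B oxidation. This is preferred to conjugate addition of an oxygen nucleophile because it is irreversible, and the bulky C6 silyl ether directs it.

13 to 12 to 11. The C4a–C4 bond is cut at the enone α-carbon, the one position where a halide can be placed regiospecifically (α-iodination) and then coupled (Stille). An enolate acylation would have to choose between C4a and C8.

11 to 10 to 8. C8a=O and C6–O are both traced to photooxygenation of the bromodiene 8 across C8a and C6, followed by reduction and loss of HBr. This gives the enone needed above and sets C6 trans to O7.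

8 to 7 and 5. The aryl ether is cut at O–C6' and not at C8–O, because the cis-diol of 6 already has the correct C8 configuration, and forming the O–aryl bond keeps it. The forward step is a copper-catalysed oxidative coupling of the C8 hydroxyl of 7 with the arylboron reagent 5. Compound 7 comes from 6 by silylation of the hydroxyl remote from bromine.

5 to 3 to 2 to 1, and 20 to 19. The C–B bond comes from the C–Br bond, the benzyl ether from the phenol, and the bromide from bromination of 1 para to the hydroxyl. The amide 20 comes from acid 19.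

## Alternatives that were turned down

Alternative 1: The disconnection is C4a–C5 and O1–C2 of unit B, back to the open-chain triketo aldehyde A2, in which unit A is already a finished chromone. In the forward step, amine-salt catalysis would add the doubly activated C4a methylene to the C5 aldehyde to close ring B, and the C8a enol oxygen would then condense with the C2 ketone to give A1.
- For it: two rings and one stereocentre arise in one operation, C6–C8 come from an acyclic sugar-type chain, and the C8 aryl ether could be set by a clean SN2 step on an acyclic carbinol. On that last point it is stronger than the copper coupling used here.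
- Against it: the aldol adduct has a C4a–H between two carbonyls next to the new C5 hydroxyl, which is the intermediate of a Knoevenagel condensation, so dehydration to C4a=C5 and then aromatisation is the expected course. The C5 configuration would rest on an uncertain preference, C8 is epimerisable through the C8a ketone, and A2 is long and fragile to assemble.
- Comparison: the chosen route sets C5 by a stereospecific C–B oxidation and protects it before any dicarbonyl chemistry, and it makes both pyranones from one reagent. It pays with more steps on ring B.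

Alternative 2: The disconnection is C5–C6 and C7–C8. In the forward step, light-induced enolisation of the pyranone aldehyde A4 under a chiral Lewis acid would give a dienol that adds the trans-enedione A5 to give A3.
- For it: two C–C bonds, ring B and all four stereocentres form in one step with pyranone B already present. In stereocentres per step and in brevity to the carbocycle it is clearly superior to the chosen route.
- Against it: C6 and C7 emerge as C-acetyl groups, so two Baeyer–Villiger oxidations and two ester cleavages are needed beside an oxidisable pyranone and a 4-methoxybenzyl ether. 4-Pyranones have competing photochemistry of their own. The C8 hydroxyl of A3 would still need arylation with retention, later and on a carbinol more prone to elimination, and unit A must be made separately.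
- Comparison: the chosen route is longer, but every oxygen enters as oxygen, every stereocentre comes from a reaction with a predictable facial course, and both heterocycles form together.

Alternative 3: The disconnection is C8a–O and C6–O. In the forward step, dye-sensitised photooxygenation of the bromodiene A7, which carries the finished chromone of unit A, followed by peroxide reduction with loss of HBr, would give A6.
- For it: this is the same reaction type as step 6 here, with the same anti facial course, so it is equal on control of C6 and on the origin of the C8a oxygen. Only one pyranone would remain to be built.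
- Against it: as the central step it forms two C–O bonds and one stereocentre and leaves C4a–C4, C5–O, C2–C3 and O1–C2 of unit B open. The chromone of unit A would have to survive all of that, although its C2'=C3' bond is a conjugate acceptor and its side-chain methylene is vinylogously acidic under the strong base that must still extend the ring B acetyl group. The repeat unit would be built twice, in two separate sequences.
- Comparison: the chosen route keeps the photooxygenation as a supporting step on the plain acetophenone ether 8, and one acylation and one cyclodehydration serve both units.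

Key step: step 14

Remark on the chemistry: 17, 18 and 21 are drawn as their C8a enols, and 14–16 form as C4a epimers whose C4a centre is erased in step 11.

## Route

Step 1
Reactants: 1 paeonol
Product: 2 1-(5-bromo-2-hydroxy-4-methoxyphenyl)ethan-1-one
Conditions: NBS, MeCN, 0 °C → rt
Reagents that add atoms: N-bromosuccinimide, O=C1CCC(=O)N1Br
Why: Electrophilic aromatic bromination; C5 is para to the hydroxyl, ortho to the methoxy group and less hindered than C3, which lies between two oxygens, so monobromination should occur there.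

Step 2
Reactants: 2 1-(5-bromo-2-hydroxy-4-methoxyphenyl)ethan-1-one
Product: 3 1-[2-(benzyloxy)-5-bromo-4-methoxyphenyl]ethan-1-one
Conditions: BnBr, K2CO3, DMF, 60 °C
Reagents that add atoms: benzyl bromide, BrCc1ccccc1
Why: Williamson etherification of the phenol; the benzyl ether keeps the phenol out of the copper coupling and the silylations and is removed in step 12.

Step 3
Reactants: 3 1-[2-(benzyloxy)-5-bromo-4-methoxyphenyl]ethan-1-one
Product: 5 potassium [5-acetyl-4-(benzyloxy)-2-methoxyphenyl]trifluoroborate, via pinacol boronate 4 (not isolated)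
Conditions: B2pin2, PdCl2(dppf) (cat.), KOAc, 1,4-dioxane, 90 °C; then KHF2, MeOH/H2O, rt
Reagents that add atoms: bis(pinacolato)diboron, CC1(C)OB(OC1(C)C)B1OC(C)(C)C(C)(C)O1; potassium hydrogen difluoride, F.[F-].[K+] (two formula units)
Why: Miyaura borylation tolerates the ketone, and fluoride exchange gives the bench-stable trifluoroborate, a suitable boron partner for copper-catalysed etherification of aliphatic alcohols.

Step 4
Reactants: 6 (1S,2S)-3-bromocyclohexa-3,5-diene-1,2-diol
Product: 7 (1S,6S)-2-bromo-6-{[tert-butyl(dimethyl)silyl]oxy}cyclohexa-2,4-dien-1-ol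
Conditions: TBSCl, imidazole, DMF, −10 °C
Reagents that add atoms: tert-butyldimethylsilyl chloride, CC(C)(C)[Si](C)(C)Cl
Why: Selective monosilylation of the cis-diol; the hydroxyl remote from bromine (C7) is less hindered and more nucleophilic than the one next to the bromoalkene (C8), a known selectivity for halodiene diols.

Step 5
Reactants: 7 (1S,6S)-2-bromo-6-{[tert-butyl(dimethyl)silyl]oxy}cyclohexa-2,4-dien-1-ol; 5 potassium [5-acetyl-4-(benzyloxy)-2-methoxyphenyl]trifluoroborate
Product: 8 aryl ether diene (C8–O–aryl, C7 silyl ether)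
Conditions: Cu(OAc)2·H2O (cat.), DMAP, 4 Å MS, O2 (1 atm), CH2Cl2, rt
Reagents that add atoms: none
Why: Chan–Lam-type oxidative C–O coupling of a secondary alcohol with an aryltrifluoroborate; the aryl group is transferred to oxygen on copper and the C8–O bond is never broken, so C8 keeps its configuration and the 7,8-cis relationship of 6 is carried into the aryl ether.

Step 6
Reactants: 8 aryl ether diene
Product: 10 (4R,5S,6S)-hydroxy enone (C8a ketone, C4a=C5, free C6 hydroxyl), via endoperoxide 9 (not isolated)
Conditions: O2, tetraphenylporphyrin (cat.), hν (visible), CH2Cl2, −78 °C; then thiourea, MeOH, −78 °C → rt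
Reagents that add atoms: dioxygen, O=O
Why: Singlet oxygen adds [4+2] across C8a and C6 from the face opposite the C7 silyloxy and C8 aryloxy groups, which sets C6 trans to O7; reduction of the O–O bond leaves a C8a bromohydrin that collapses to the ketone with loss of HBr, as known for halodiene diol derivatives.

Step 7
Reactants: 10 (4R,5S,6S)-hydroxy enone
Product: 11 (4R,5R,6S)-bis-silyl enone
Conditions: TBSCl, imidazole, DMF, rt
Reagents that add atoms: tert-butyldimethylsilyl chloride, CC(C)(C)[Si](C)(C)Cl
Why: Standard silylation of the secondary allylic alcohol under weakly basic conditions; the bulky C6 silyl ether is the control element for step 10.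

Step 8
Reactants: 11 (4R,5R,6S)-bis-silyl enone
Product: 12 (4R,5R,6S)-2-iodo enone (iodine on C4a)
Conditions: I2, pyridine, CH2Cl2, 0 °C → rt
Reagents that add atoms: iodine, II
Why: α-Iodination of the enone by conjugate addition of pyridine, iodination of the enolate and elimination; a routine reaction of 4-silyloxycyclohexenones that places the coupling handle on C4a only.

Step 9
Reactants: 12 (4R,5R,6S)-2-iodo enone
Product: 13 (4R,5R,6S)-2-(1-ethoxyethenyl) enone
Conditions: Bu3SnC(OEt)=CH2, Pd2(dba)3 (cat.), AsPh3, CuI, DMF, 45 °C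
Reagents that add atoms: tributyl(1-ethoxyethenyl)stannane, CCCC[Sn](CCCC)(CCCC)C(=C)OCC
Why: Stille coupling of the α-iodoenone under neutral conditions forms C4a–C4; the enol ether is a masked acetyl group that leaves C4a=C5 an ordinary enone for the next step.

Step 10
Reactants: 13 (4R,5R,6S)-2-(1-ethoxyethenyl) enone
Product: 15 (3S,4R,5R,6S)-β-hydroxy ketone (free C5 hydroxyl), via C5 pinacol boronate 14 (not isolated)
Conditions: B2pin2, CuCl (cat.), Xantphos (cat.), NaOtBu (cat.), MeOH, THF, 0 °C → rt; then NaBO3·4H2O, THF/H2O, rt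
Reagents that add atoms: sodium perborate tetrahydrate, [Na+].[Na+].O[B-]1(O)OO[B-](O)(O)OO1 (the oxygen on C5); bis(pinacolato)diboron, CC1(C)OB(OC1(C)C)B1OC(C)(C)C(C)(C)O1 (boron of 14 only)
Why: Copper-catalysed conjugate borylation of the enone; the boryl copper species should add to C5 by axial attack anti to the adjacent C6 silyloxy group, and perborate oxidises the C–B bond with retention, so that O5 ends trans to O6 and cis to O7 (5S). Together the two operations are an irreversible formal conjugate hydration.

Step 11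
Reactants: 15 (3S,4R,5R,6S)-β-hydroxy ketone
Product: 17 benzyl-protected 2-acetylcyclohexanone enol, via tris-silyl enol ether 16 (not isolated)
Conditions: TBSOTf, 2,6-lutidine, CH2Cl2, −78 °C; then 0.5 M HCl, THF, 0 °C
Reagents that add atoms: tert-butyldimethylsilyl trifluoromethanesulfonate, CC(C)(C)[Si](C)(C)OS(=O)(=O)C(F)(F)F; water, O
Why: Silyl triflate silylates the hindered C5 alcohol under buffered conditions, and brief aqueous acid hydrolyses the enol ether to the acetyl group while the secondary silyl ethers survive; the product is the hydrogen-bonded enol of the 2-acylcyclohexanone, which erases the C4a centre.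

Step 12
Reactants: 17 benzyl-protected 2-acetylcyclohexanone enol
Product: 18 bis-methyl ketone (free phenol)
Conditions: H2 (1 atm), Pd/C (10 wt %), EtOAc, rt
Reagents that add atoms: none
Why: Hydrogenolysis of the aryl benzyl ether; the silyl ethers, the chelated tetrasubstituted enol and the ortho-oxygenated aryl ketone should not react at 1 atm.

Step 13
Reactants: 19 3-phenylpropanoic acid
Product: 20 N-methoxy-N-methyl-3-phenylpropanamide
Conditions: MeNH(OMe)·HCl, EDC·HCl, N-methylmorpholine, CH2Cl2, 0 °C → rt
Reagents that add atoms: N,O-dimethylhydroxylamine hydrochloride, CNOC.Cl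
Why: Carbodiimide-mediated amide formation, the standard route to a Weinreb amide.

Step 14
Reactants: 18 bis-methyl ketone; 20 N-methoxy-N-methyl-3-phenylpropanamide
Product: 21 bis-1,3-diketone
Conditions: LiN(iPr)2 (4.4 equiv), THF, −78 °C; then 20 (2.6 equiv), −78 → −30 °C; AcOH, −78 °C
Reagents that add atoms: N-methoxy-N-methyl-3-phenylpropanamide, CON(C)C(=O)CCc1ccccc1 (the second molecule of 20, which supplies the second 3-phenylpropanoyl unit)
Why: LiN(iPr)2 removes the phenol and enol protons and then one proton from each methyl group, giving the phenoxide–enolate of the acetophenone and the dianion of the β-diketone; a silylamide base would be too weak for the second deprotonation of the diketone enolate. Each of the two terminal carbanions adds to one molecule of the Weinreb amide 20, and the chelated N-methoxy-N-methyl tetrahedral adducts persist until the acid quench, so no ketone is released in the flask and neither over-addition nor proton transfer to unreacted carbanion can occur. The closest known reactions are the C-acylation of 2-hydroxyacetophenone dianions on the way to chromones and the terminal acylation of β-diketone dianions to 1,3,5-triketones. Two C–C bonds (C2–C3 and C2'–C3') are formed; no ring is closed and no stereocentre is created, and C5–C8 are spectators. The step needs site selectivity only: the methyl carbons must react rather than the oxygens, C4a or C8–H. This is secured because the last-formed and most basic sites of the polyanion are the unhindered methyl carbanions, the oxygens are tied up as lithium chelates, and the C8 methine is flanked by the aryloxy and silyloxy groups. The main hazard is E1cB loss of the C5 silyloxy group from the diketone enolate, which the low temperature and the quench at −78 °C are meant to suppress.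

Step 15
Reactants: 21 bis-1,3-diketone
Product: 22 (5S,6R,7R,8S)-tris-silyl ether of the target
Conditions: CF3CO2H, CH2Cl2, 0 °C → rt
Reagents that add atoms: none
Why: Acid-mediated cyclodehydration; the phenol oxygen of unit A and the C8a enol oxygen of unit B each add to their C2 carbonyl (6-exo-trig) and the hemiketals lose water, as known for 1-(2-hydroxyaryl)-1,3-diketones (chromones) and 1,3,5-triketones (4-pyranones).

Step 16
Reactants: 22 (5S,6R,7R,8S)-tris-silyl ether of the target
Product: 23 target, (5S,6R,7S,8S)-5,6,7-trihydroxy-8-{[7-methoxy-4-oxo-2-(2-phenylethyl)-4H-chromen-6-yl]oxy}-2-(2-phenylethyl)-5,6,7,8-tetrahydro-4H-chromen-4-one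
Conditions: HF·pyridine, pyridine, THF, 0 °C → rt
Reagents that add atoms: none
Why: Fluoride cleaves the three secondary silyl ethers under buffered, weakly acidic conditions that should neither ionise C5–O or C8–O nor trigger base-induced elimination.

## Compound list

1 | paeonol, 1-(2-hydroxy-4-methoxyphenyl)ethan-1-one | COc1ccc(C(C)=O)c(O)c1 | starting material
2 | 1-(5-bromo-2-hydroxy-4-methoxyphenyl)ethan-1-one | COc1cc(O)c(C(C)=O)cc1Br | intermediate
3 | 1-[2-(benzyloxy)-5-bromo-4-methoxyphenyl]ethan-1-one | COc1cc(OCc2ccccc2)c(C(C)=O)cc1Br | intermediate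
4 | 1-[2-(benzyloxy)-4-methoxy-5-(4,4,5,5-tetramethyl-1,3,2-dioxaborolan-2-yl)phenyl]ethan-1-one | COc1cc(OCc2ccccc2)c(C(C)=O)cc1B1OC(C)(C)C(C)(C)O1 | intermediate (not isolated)
5 | potassium [5-acetyl-4-(benzyloxy)-2-methoxyphenyl]trifluoroborate | [K+].COc1cc(OCc2ccccc2)c(C(C)=O)cc1[B-](F)(F)F | intermediate
6 | (1S,2S)-3-bromocyclohexa-3,5-diene-1,2-diol | O[C@H]1C=CC=C(Br)[C@H]1O | starting material
7 | (1S,6S)-2-bromo-6-{[tert-butyl(dimethyl)silyl]oxy}cyclohexa-2,4-dien-1-ol | O[C@@H]1C(Br)=CC=C[C@@H]1O[Si](C)(C)C(C)(C)C | intermediate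
8 | 1-[2-(benzyloxy)-5-{[(1S,6S)-2-bromo-6-{[tert-butyl(dimethyl)silyl]oxy}cyclohexa-2,4-dien-1-yl]oxy}-4-methoxyphenyl]ethan-1-one | CC(=O)c1cc(O[C@@H]2C(Br)=CC=C[C@@H]2O[Si](C)(C)C(C)(C)C)c(OC)cc1OCc1ccccc1 | intermediate
9 | endoperoxide of 8: 1-{2-(benzyloxy)-5-[(1-bromo-8-{[tert-butyl(dimethyl)silyl]oxy}-2,3-dioxabicyclo[2.2.2]oct-5-en-7-yl)oxy]-4-methoxyphenyl}ethan-1-one, peroxide bridge from C8a to C6 on the face opposite the C7 silyloxy and C8 aryloxy groups, C7 and C8 as in 8 | CC(=O)c1cc(O[C@@H]2[C@@]3(Br)OO[C@H](C=C3)[C@@H]2O[Si](C)(C)C(C)(C)C)c(OC)cc1OCc1ccccc1 | intermediate (not isolated)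
10 | (4R,5S,6S)-6-[5-acetyl-4-(benzyloxy)-2-methoxyphenoxy]-5-{[tert-butyl(dimethyl)silyl]oxy}-4-hydroxycyclohex-2-en-1-one | CC(=O)c1cc(O[C@@H]2C(=O)C=C[C@@H](O)[C@@H]2O[Si](C)(C)C(C)(C)C)c(OC)cc1OCc1ccccc1 | intermediate
11 | (4R,5R,6S)-6-[5-acetyl-4-(benzyloxy)-2-methoxyphenoxy]-4,5-bis{[tert-butyl(dimethyl)silyl]oxy}cyclohex-2-en-1-one | CC(=O)c1cc(O[C@@H]2C(=O)C=C[C@@H](O[Si](C)(C)C(C)(C)C)[C@@H]2O[Si](C)(C)C(C)(C)C)c(OC)cc1OCc1ccccc1 | intermediate
12 | (4R,5R,6S)-6-[5-acetyl-4-(benzyloxy)-2-methoxyphenoxy]-4,5-bis{[tert-butyl(dimethyl)silyl]oxy}-2-iodocyclohex-2-en-1-one | CC(=O)c1cc(O[C@@H]2C(=O)C(I)=C[C@@H](O[Si](C)(C)C(C)(C)C)[C@@H]2O[Si](C)(C)C(C)(C)C)c(OC)cc1OCc1ccccc1 | intermediate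
13 | (4R,5R,6S)-6-[5-acetyl-4-(benzyloxy)-2-methoxyphenoxy]-4,5-bis{[tert-butyl(dimethyl)silyl]oxy}-2-(1-ethoxyethenyl)cyclohex-2-en-1-one | CC(=O)c1cc(O[C@@H]2C(=O)C(C(=C)OCC)=C[C@@H](O[Si](C)(C)C(C)(C)C)[C@@H]2O[Si](C)(C)C(C)(C)C)c(OC)cc1OCc1ccccc1 | intermediate
14 | (3S,4R,5R,6S)-6-[5-acetyl-4-(benzyloxy)-2-methoxyphenoxy]-4,5-bis{[tert-butyl(dimethyl)silyl]oxy}-2-(1-ethoxyethenyl)-3-(4,4,5,5-tetramethyl-1,3,2-dioxaborolan-2-yl)cyclohexan-1-one, C2 (= C4a) epimers | CC(=O)c1cc(O[C@@H]2C(=O)C(C(=C)OCC)[C@H](B3OC(C)(C)C(C)(C)O3)[C@@H](O[Si](C)(C)C(C)(C)C)[C@@H]2O[Si](C)(C)C(C)(C)C)c(OC)cc1OCc1ccccc1 | intermediate (not isolated)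
15 | (3S,4R,5R,6S)-6-[5-acetyl-4-(benzyloxy)-2-methoxyphenoxy]-4,5-bis{[tert-butyl(dimethyl)silyl]oxy}-2-(1-ethoxyethenyl)-3-hydroxycyclohexan-1-one, C2 (= C4a) epimers | CC(=O)c1cc(O[C@@H]2C(=O)C(C(=C)OCC)[C@H](O)[C@@H](O[Si](C)(C)C(C)(C)C)[C@@H]2O[Si](C)(C)C(C)(C)C)c(OC)cc1OCc1ccccc1 | intermediate
16 | (3S,4R,5R,6S)-6-[5-acetyl-4-(benzyloxy)-2-methoxyphenoxy]-3,4,5-tris{[tert-butyl(dimethyl)silyl]oxy}-2-(1-ethoxyethenyl)cyclohexan-1-one, C2 (= C4a) epimers | CC(=O)c1cc(O[C@@H]2C(=O)C(C(=C)OCC)[C@H](O[Si](C)(C)C(C)(C)C)[C@@H](O[Si](C)(C)C(C)(C)C)[C@@H]2O[Si](C)(C)C(C)(C)C)c(OC)cc1OCc1ccccc1 | intermediate (not isolated)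
17 | 1-[5-{[(1S,4S,5R,6R)-3-acetyl-4,5,6-tris{[tert-butyl(dimethyl)silyl]oxy}-2-hydroxycyclohex-2-en-1-yl]oxy}-2-(benzyloxy)-4-methoxyphenyl]ethan-1-one | CC(=O)c1cc(O[C@@H]2C(O)=C(C(C)=O)[C@H](O[Si](C)(C)C(C)(C)C)[C@@H](O[Si](C)(C)C(C)(C)C)[C@@H]2O[Si](C)(C)C(C)(C)C)c(OC)cc1OCc1ccccc1 | intermediate
18 | 1-[5-{[(1S,4S,5R,6R)-3-acetyl-4,5,6-tris{[tert-butyl(dimethyl)silyl]oxy}-2-hydroxycyclohex-2-en-1-yl]oxy}-2-hydroxy-4-methoxyphenyl]ethan-1-one | CC(=O)c1cc(O[C@@H]2C(O)=C(C(C)=O)[C@H](O[Si](C)(C)C(C)(C)C)[C@@H](O[Si](C)(C)C(C)(C)C)[C@@H]2O[Si](C)(C)C(C)(C)C)c(OC)cc1O | intermediate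
19 | 3-phenylpropanoic acid | OC(=O)CCc1ccccc1 | starting material
20 | N-methoxy-N-methyl-3-phenylpropanamide | CON(C)C(=O)CCc1ccccc1 | intermediate
21 | 1-[2-hydroxy-4-methoxy-5-({(1S,4S,5R,6R)-4,5,6-tris{[tert-butyl(dimethyl)silyl]oxy}-2-hydroxy-3-(3-oxo-5-phenylpentanoyl)cyclohex-2-en-1-yl}oxy)phenyl]-5-phenylpentane-1,3-dione | O=C(CC(=O)CCc1ccccc1)c1cc(O[C@@H]2C(O)=C(C(=O)CC(=O)CCc3ccccc3)[C@H](O[Si](C)(C)C(C)(C)C)[C@@H](O[Si](C)(C)C(C)(C)C)[C@@H]2O[Si](C)(C)C(C)(C)C)c(OC)cc1O | intermediate
22 | (5S,6R,7R,8S)-5,6,7-tris{[tert-butyl(dimethyl)silyl]oxy}-8-{[7-methoxy-4-oxo-2-(2-phenylethyl)-4H-chromen-6-yl]oxy}-2-(2-phenylethyl)-5,6,7,8-tetrahydro-4H-chromen-4-one | COc1cc2oc(CCc3ccccc3)cc(=O)c2cc1O[C@@H]1c2oc(CCc3ccccc3)cc(=O)c2[C@H](O[Si](C)(C)C(C)(C)C)[C@@H](O[Si](C)(C)C(C)(C)C)[C@@H]1O[Si](C)(C)C(C)(C)C | intermediate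
23 | (5S,6R,7S,8S)-5,6,7-trihydroxy-8-{[7-methoxy-4-oxo-2-(2-phenylethyl)-4H-chromen-6-yl]oxy}-2-(2-phenylethyl)-5,6,7,8-tetrahydro-4H-chromen-4-one | COc1cc2oc(CCc3ccccc3)cc(=O)c2cc1O[C@@H]1c2oc(CCc3ccccc3)cc(=O)c2[C@H](O)[C@@H](O)[C@@H]1O | target

## Step count and least certain steps

Total step count: 16 (3 for the aryltrifluoroborate, 1 for the amide, 12 on the main line). Longest linear sequence: 14 steps, from 1 through steps 1–3, 5–12 and 14–16. From 6 it is 12 steps.

Step 14 (key step). The second acylation may stall because the tetra-lithiated species aggregates and the amide is a modest electrophile. The warming then needed would invite β-elimination of the C5 silyloxy group from the diketone enolate, or deprotonation at C8 with epimerisation. Fallback, from 17 back to 21: the same two C–C bonds are made by aldol addition and oxidation instead of acylation. The trianion of the benzyl ether 17 (LiN(iPr)2, THF, −78 °C) is treated with 3-phenylpropanal, a far stronger electrophile that should react fully at −78 °C at both methyl carbanions, to give the bis(β-hydroxy ketone) F1 as carbinol epimers. Oxidation of both carbinols with the Dess–Martin periodinane (NaHCO3, CH2Cl2, 0 °C), with the phenol still protected, gives the bis-1,3-diketone benzyl ether F2. Hydrogenolysis as in step 12 (H2, Pd/C) then gives 21.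

Step 5. The C8 hydroxyl is the hindered, less nucleophilic one of the diol. Aryl transfer may therefore be slow, so that protodeboronation and hydroxylation of 5 outrun etherification, and the dienol may be oxidised and aromatise. Fallback, from 7 back to 8: the ether bond is made at the sp3 carbon by two successive inversions. A Mitsunobu reaction of 7 with 4-nitrobenzoic acid (PPh3, diisopropyl azodicarboxylate) inverts C8 and gives (1R,6S)-2-bromo-6-{[tert-butyl(dimethyl)silyl]oxy}cyclohexa-2,4-dien-1-yl 4-nitrobenzoate F3. Methanolysis (K2CO3, MeOH) gives the trans alcohol F4. A second Mitsunobu reaction with the phenol 1-[2-(benzyloxy)-5-hydroxy-4-methoxyphenyl]ethan-1-one F5, made from 5 by oxidation with KHSO5 in acetone/water, inverts C8 again and gives 8.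

Step 10. Conjugate addition to the α-branched enone, which also carries a donor enol ether, may be slow. Prolonged exposure to the alkoxide co-catalyst could then epimerise C8 or eliminate the C7 silyloxy group from the C8 enolate, and attack syn to O6 cannot be excluded. Fallback, from 13 back to 17: the oxygen is brought in by a peroxide nucleophile onto a far stronger acceptor. Brief hydrolysis of 13 (0.5 M HCl, THF, 0 °C) gives the 2-acetyl enone F6. Weitz–Scheffer epoxidation (tBuOOH, DBU, CH2Cl2, 0 °C), in which the peroxide adds to C5 anti to the C6 silyloxy group and ring closure makes the addition irreversible, gives the epoxy diketone F7. SmI2 (THF/MeOH, −78 °C) cleaves the C4a–O bond and gives the β-hydroxy diketone F8. Silylation (TBSOTf, 2,6-lutidine, then dilute acid to cleave the enol silyl ether) gives 17.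

Step 15. Once pyranone B forms, the C5 silyloxy group sits at a vinylogous, benzylic-type position. Acid may ionise or desilylate it and start elimination towards an aromatic chromone, and the triketone may close more slowly than the aryl diketone. Fallback, from 21 back to 22: the two rings are closed one after the other without strong acid. Warming 21 with pyridinium p-toluenesulfonate in toluene closes only the aryl diketone and gives the chromone F9. Pyranone B is then closed with PPh3/CCl4 in THF at rt, where an enol oxygen is activated as an oxyphosphonium leaving group and the ring forms by addition–elimination, a method known for 1,3,5-triketones bearing adjacent stereocentres. This gives 22.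

## Further compounds

F1 | step 14 | 1-[2-(benzyloxy)-4-methoxy-5-({(1S,4S,5R,6R)-4,5,6-tris{[tert-butyl(dimethyl)silyl]oxy}-2-hydroxy-3-(3-hydroxy-5-phenylpentanoyl)cyclohex-2-en-1-yl}oxy)phenyl]-3-hydroxy-5-phenylpentan-1-one, both new carbinol centres as epimer mixtures | OC(CCc1ccccc1)CC(=O)c1cc(O[C@@H]2C(O)=C(C(=O)CC(O)CCc3ccccc3)[C@H](O[Si](C)(C)C(C)(C)C)[C@@H](O[Si](C)(C)C(C)(C)C)[C@@H]2O[Si](C)(C)C(C)(C)C)c(OC)cc1OCc1ccccc1
F2 | step 14 | 1-[2-(benzyloxy)-4-methoxy-5-({(1S,4S,5R,6R)-4,5,6-tris{[tert-butyl(dimethyl)silyl]oxy}-2-hydroxy-3-(3-oxo-5-phenylpentanoyl)cyclohex-2-en-1-yl}oxy)phenyl]-5-phenylpentane-1,3-dione | O=C(CCc1ccccc1)CC(=O)c1cc(O[C@@H]2C(O)=C(C(=O)CC(=O)CCc3ccccc3)[C@H](O[Si](C)(C)C(C)(C)C)[C@@H](O[Si](C)(C)C(C)(C)C)[C@@H]2O[Si](C)(C)C(C)(C)C)c(OC)cc1OCc1ccccc1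
F3 | step 5 | (1R,6S)-2-bromo-6-{[tert-butyl(dimethyl)silyl]oxy}cyclohexa-2,4-dien-1-yl 4-nitrobenzoate | O=C(O[C@H]1C(Br)=CC=C[C@@H]1O[Si](C)(C)C(C)(C)C)c1ccc(cc1)[N+](=O)[O-]
F4 | step 5 | (1R,6S)-2-bromo-6-{[tert-butyl(dimethyl)silyl]oxy}cyclohexa-2,4-dien-1-ol | O[C@H]1C(Br)=CC=C[C@@H]1O[Si](C)(C)C(C)(C)C
F5 | step 5 | 1-[2-(benzyloxy)-5-hydroxy-4-methoxyphenyl]ethan-1-one | COc1cc(OCc2ccccc2)c(C(C)=O)cc1O
F6 | step 10 | (4R,5R,6S)-2-acetyl-6-[5-acetyl-4-(benzyloxy)-2-methoxyphenoxy]-4,5-bis{[tert-butyl(dimethyl)silyl]oxy}cyclohex-2-en-1-one | CC(=O)c1cc(O[C@@H]2C(=O)C(C(C)=O)=C[C@@H](O[Si](C)(C)C(C)(C)C)[C@@H]2O[Si](C)(C)C(C)(C)C)c(OC)cc1OCc1ccccc1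
F7 | step 10 | 1-acetyl-3-[5-acetyl-4-(benzyloxy)-2-methoxyphenoxy]-4,5-bis{[tert-butyl(dimethyl)silyl]oxy}-7-oxabicyclo[4.1.0]heptan-2-one, oxirane oxygen (on C4a and C5) trans to the C6 silyloxy group, C6–C8 as in 13 | CC(=O)c1cc(O[C@@H]2C(=O)[C@]3(C(C)=O)O[C@@H]3[C@@H](O[Si](C)(C)C(C)(C)C)[C@@H]2O[Si](C)(C)C(C)(C)C)c(OC)cc1OCc1ccccc1
F8 | step 10 | 1-[5-{[(1S,4S,5R,6R)-3-acetyl-5,6-bis{[tert-butyl(dimethyl)silyl]oxy}-2,4-dihydroxycyclohex-2-en-1-yl]oxy}-2-(benzyloxy)-4-methoxyphenyl]ethan-1-one | CC(=O)c1cc(O[C@@H]2C(O)=C(C(C)=O)[C@H](O)[C@@H](O[Si](C)(C)C(C)(C)C)[C@@H]2O[Si](C)(C)C(C)(C)C)c(OC)cc1OCc1ccccc1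
F9 | step 15 | 7-methoxy-2-(2-phenylethyl)-6-({(1S,4S,5R,6R)-4,5,6-tris{[tert-butyl(dimethyl)silyl]oxy}-2-hydroxy-3-(3-oxo-5-phenylpentanoyl)cyclohex-2-en-1-yl}oxy)-4H-chromen-4-one | COc1cc2oc(CCc3ccccc3)cc(=O)c2cc1O[C@@H]1C(O)=C(C(=O)CC(=O)CCc2ccccc2)[C@H](O[Si](C)(C)C(C)(C)C)[C@@H](O[Si](C)(C)C(C)(C)C)[C@@H]1O[Si](C)(C)C(C)(C)C
A1 | alternative 1 | (5S,6R,7R,8S)-6,7-bis{[tert-butyl(dimethyl)silyl]oxy}-5-hydroxy-8-{[7-methoxy-4-oxo-2-(2-phenylethyl)-4H-chromen-6-yl]oxy}-2-(2-phenylethyl)-5,6,7,8-tetrahydro-4H-chromen-4-one | COc1cc2oc(CCc3ccccc3)cc(=O)c2cc1O[C@@H]1c2oc(CCc3ccccc3)cc(=O)c2[C@H](O)[C@@H](O[Si](C)(C)C(C)(C)C)[C@@H]1O[Si](C)(C)C(C)(C)C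
A2 | alternative 1 | (2S,3R,4S)-2,3-bis{[tert-butyl(dimethyl)silyl]oxy}-4-{[7-methoxy-4-oxo-2-(2-phenylethyl)-4H-chromen-6-yl]oxy}-5,7,9-trioxo-11-phenylundecanal | O=C[C@@H](O[Si](C)(C)C(C)(C)C)[C@H](O[Si](C)(C)C(C)(C)C)[C@H](Oc1cc2c(cc1OC)oc(CCc1ccccc1)cc2=O)C(=O)CC(=O)CC(=O)CCc1ccccc1
A3 | alternative 2 | (5R,6S,7S,8S)-6,7-diacetyl-8-hydroxy-5-[(4-methoxyphenyl)methoxy]-2-(2-phenylethyl)-5,6,7,8-tetrahydro-4H-chromen-4-one | O[C@@H]1c2oc(CCc3ccccc3)cc(=O)c2[C@H](OCc2ccc(OC)cc2)[C@@H](C(C)=O)[C@@H]1C(C)=O
A4 | alternative 2 | 3-{[(4-methoxyphenyl)methoxy]methyl}-4-oxo-6-(2-phenylethyl)-4H-pyran-2-carbaldehyde | O=Cc1oc(CCc2ccccc2)cc(=O)c1COCc1ccc(OC)cc1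
A5 | alternative 2 | (E)-hex-3-ene-2,5-dione | CC(=O)/C=C/C(C)=O
A6 | alternative 3 | (4R,5S,6S)-5-{[tert-butyl(dimethyl)silyl]oxy}-4-hydroxy-6-{[7-methoxy-4-oxo-2-(2-phenylethyl)-4H-chromen-6-yl]oxy}cyclohex-2-en-1-one | COc1cc2oc(CCc3ccccc3)cc(=O)c2cc1O[C@@H]1C(=O)C=C[C@@H](O)[C@@H]1O[Si](C)(C)C(C)(C)C
A7 | alternative 3 | 6-{[(1S,6S)-2-bromo-6-{[tert-butyl(dimethyl)silyl]oxy}cyclohexa-2,4-dien-1-yl]oxy}-7-methoxy-2-(2-phenylethyl)-4H-chromen-4-one | COc1cc2oc(CCc3ccccc3)cc(=O)c2cc1O[C@@H]1C(Br)=CC=C[C@@H]1O[Si](C)(C)C(C)(C)C
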